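**Plan**

1. The target is a (1S,2R)-1-aryl-1,2-dihydronaphthalene-3-carbaldehyde (C1 = CH–aryl, C2 = CH–CH2OH, C3 = C–CHO, C4 = CH=; ring A = benzo ring, ring B = carbocycle). The retrosynthesis cuts ring B twice in one operation: C4=C3 (aldol-condensation retron, ring A aldehyde carbon plus a CH2CHO unit) and C8a–C1 (Friedel–Crafts retron, benzylic cation at C1).
2. Enabling feature: C1 is benzylic to a 4-oxygenated aryl ring (stabilised cation), and C8a is ortho/para to the 8- and 6-OMe groups of ring A. A helper oxygen placed on C1 forms, with the C2–CH2O oxygen, a 1,3-diol that can carry the ring A aldehyde as a 1,3-dioxane.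
3. This temporary ring is the tether. A Lewis acid opens it to an oxocarbenium ion that bonds to the enol carbon C3; the helper oxygen then leaves C1 as the cation that ring A captures. Tether and helper oxygen are consumed in the event itself.
4. Forward order: aldol (C1–C2 chain, allyl as masked CH2CHO), reduction to the 1,3-diol, dioxane formation with the ring A aldehyde, alkene cleavage, cascade closing ring B, removal of protecting groups.
5. Stereochemistry: C2 comes from an Evans syn-aldol with (4S)-4-benzyloxazolidin-2-one. C1 is set in the cascade, trans to the C2 substituent, by substrate control. The aldol carbinol centre and the acetal centre are sacrificial.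

Key step: step 8

Remark: ArSi = 4-[(tert-butyldimethylsilyl)oxy]-3,5-dimethoxyphenyl; ArAc = 4-acetoxy-3,5-dimethoxyphenyl. Compounds 13, 15 and 16 are expected as mixtures at centres or double bonds that are destroyed later, so these are left open in their SMILES.

**Route**

Step 1
Reactants: 1 syringaldehyde (4-hydroxy-3,5-dimethoxybenzaldehyde)
Product: 2 4-[(tert-butyldimethylsilyl)oxy]-3,5-dimethoxybenzaldehyde (ArSi–CHO)
Conditions: TBSCl, imidazole, DMF, rt
Reagents that add atoms: tert-butyldimethylsilyl chloride, CC(C)(C)[Si](C)(C)Cl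
Why: Standard silylation of a phenol; the aryl silyl ether survives the following steps and keeps the oxygen a para donor for the later cation at C1.

Step 2
Reactants: 3 (4S)-4-benzyl-1,3-oxazolidin-2-one; 4 pent-4-enoyl chloride
Product: 5 (4S)-4-benzyl-3-(pent-4-enoyl)-1,3-oxazolidin-2-one
Conditions: Et3N, DMAP (cat.), CH2Cl2, 0 °C → rt
Reagents that add atoms: none
Why: DMAP-catalysed N-acylation of the oxazolidinone with an acid chloride; the auxiliary centre is not touched.

Step 3
Reactants: 5 (4S)-4-benzyl-3-(pent-4-enoyl)-1,3-oxazolidin-2-one; 2 ArSi–CHO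
Product: 8 (4S)-4-benzyl-3-[(2S)-2-[(S)-ArSi(hydroxy)methyl]pent-4-enoyl]-1,3-oxazolidin-2-one, via Z-boron enolate 6 (not isolated), via boron aldolate 7 (not isolated)
Conditions: Bu2BOTf, iPr2NEt, CH2Cl2, −78 → 0 °C; then 2, −78 → 0 °C; then pH 7 buffer, MeOH, H2O2 (30% aq.), 0 °C
Reagents that add atoms: none
Why: Evans syn-aldol; the Z-boron enolate reacts through a closed chair (Zimmerman–Traxler) transition state on the enolate face remote from the benzyl group, which should give the (2S,3S) syn adduct and thereby sets the future C2.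

Step 4
Reactants: 8 aldol adduct
Product: 9 (1S,2R)-1-ArSi-2-(prop-2-en-1-yl)propane-1,3-diol
Conditions: LiBH4, H2O (1 equiv), Et2O, 0 °C
Reagents that add atoms: none
Why: Reductive cleavage of the N-acyl oxazolidinone to the primary alcohol; no stereocentre is touched (the descriptor at the former α-carbon changes from S to R only through CIP priorities).

Step 5
Reactants: 1 syringaldehyde
Product: 10 4-formyl-2,6-dimethoxyphenyl acetate (ArAc–CHO)
Conditions: Ac2O, pyridine, DMAP (cat.), CH2Cl2, rt
Reagents that add atoms: acetic anhydride, CC(=O)OC(C)=O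
Why: Standard phenol acetylation; the acyloxy group is deliberately a poor para donor towards the future C4 while leaving the nucleophilic ring A carbon (meta to it) almost unaffected.

Step 6
Reactants: 9 diol; 10 ArAc–CHO
Product: 12 (2S,4S,5R)-2-ArAc-4-ArSi-5-(prop-2-en-1-yl)-1,3-dioxane, via dimethyl acetal 11 (not isolated)
Conditions: 10, HC(OMe)3, CSA (cat.), CH2Cl2, rt; then 9, 5 Å MS, rt
Reagents that add atoms: none
Why: Acid-catalysed transacetalisation of a 1,3-diol under thermodynamic control should place the 2-aryl group equatorial and cis to the 4-aryl group (2S); this centre is lost later in any case.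

Step 7
Reactants: 12 allyl dioxane
Product: 14 2-[(2S,4S,5R)-2-ArAc-4-ArSi-1,3-dioxan-5-yl]acetaldehyde, via vicinal diol 13 (not isolated)
Conditions: OsO4 (cat.), NaIO4, 2,6-lutidine, 1,4-dioxane/H2O, rt
Reagents that add atoms: osmium tetroxide, O=[Os](=O)(=O)=O (catalytic oxygen carrier); sodium periodate, [Na+].[O-]I(=O)(=O)=O (terminal oxygen source)
Why: Lemieux–Johnson oxidation (dihydroxylation, then glycol cleavage) under buffered, near-neutral conditions that the acetal, aryl acetate and aryl silyl ether should tolerate; no stereocentre is touched.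

Step 8
Reactants: 14 dioxane aldehyde
Product: 18 (1S,2R)-7-acetoxy-1-ArSi-6,8-dimethoxy-2-[(trimethylsilyloxy)methyl]-1,2-dihydronaphthalene-3-carbaldehyde, via enol silane 15 (not isolated), via tetrahydrofuran aldehyde 16 (not isolated), via seco enal 17 (not isolated)
Conditions: iPr2NEt (3.0 equiv), TMSOTf (3.5 equiv, in two portions), CH2Cl2, −78 → 0 °C; cold NaHCO3 (aq.) wash; used crude
Reagents that add atoms: trimethylsilyl trifluoromethanesulfonate, C[Si](C)(C)OS(=O)(=O)C(F)(F)F
Why: Proposed new method: soft enolisation gives enol silane 15, TMSOTf opens the benzylidene acetal to an aryl oxocarbenium ion that is captured by the tethered enol carbon (new C4–C3 bond, tetrahydrofuran 16), a second soft enolisation expels the ring oxygen from the β-position (E1cB) to give the (E)-enal 17, and TMSOTf then ionises the benzylic silyl ether so that ring A closes on the cation (new C8a–C1 bond). The closest known reaction types are the Lewis-acid aldol of enol silanes with acetals (Mukaiyama type, with the oxygen-to-carbon transposition of a Petasis–Ferrier rearrangement) for the first bond, and the acid-induced conversion of 2,5-diaryltetrahydrofuran lignans and of sinapate-derived quinone methides into 1-aryl-1,2-dihydronaphthalenes for the second; their merger on a 1,3-dioxane tether is without direct precedent. The transient tetrahydrofuran closes by a Prins-type 5-endo-trig attack on the endocyclic oxocarbenium ion with the enol silane exocyclic (5-enolexo) and is reopened, while ring B closes by a 6-exo-trig Friedel–Crafts attack of C8a on the benzylic cation whose aryl π system stays outside the ring. C2 is untouched because it is never α to the aldehyde, and the new C1 centre is controlled by C2: in the cation the C2–H bond eclipses the aryl plane (allylic 1,3-strain), ring A is tethered to one face and bonds anti to the CH2OSiMe3 group, giving the 1,2-trans isomer, which is also the more stable one (both substituents pseudoaxial, away from the peri 8-OMe). The step needs C1, not C4, to become the cationic carbon, ring A and not the pendant ring to act as the nucleophile, and ring closure to outrun loss of the C2 proton (which would erode the enantiomeric purity). This is secured by the acetate on ring A (para to C4, meta to the attacking carbon), the silyl ether on the pendant ring (para donor to C1), the formyl group that turns any C4–O cleavage into enal formation, the low temperature and the intramolecularity; the two ortho positions of ring A are equivalent, so no regiochemical issue arises.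

Step 9
Reactants: 18 cyclised trimethylsilyl ether
Product: 19 (1S,2R)-7-hydroxy-1-(4-hydroxy-3,5-dimethoxyphenyl)-2-(hydroxymethyl)-6,8-dimethoxy-1,2-dihydronaphthalene-3-carbaldehyde
Conditions: K2CO3, MeOH (degassed), argon, 0 °C → rt; NH4Cl (aq.)
Reagents that add atoms: none
Why: Base-mediated methanolysis should cleave the aryl acetate, the aryl silyl ether and the primary trimethylsilyl ether in one operation; C2 is not vinylogously acidic (it sits on the α-carbon of the enal) and C1 carries no leaving group, so both centres should be retained.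

**Compound list**

1 | syringaldehyde (4-hydroxy-3,5-dimethoxybenzaldehyde) | COc1cc(C=O)cc(OC)c1O | starting material
2 | 4-[(tert-butyldimethylsilyl)oxy]-3,5-dimethoxybenzaldehyde | COc1cc(C=O)cc(OC)c1O[Si](C)(C)C(C)(C)C | intermediate
3 | (4S)-4-benzyl-1,3-oxazolidin-2-one | O=C1OC[C@H](Cc2ccccc2)N1 | starting material
4 | pent-4-enoyl chloride | C=CCCC(=O)Cl | starting material
5 | (4S)-4-benzyl-3-(pent-4-enoyl)-1,3-oxazolidin-2-one | O=C1OC[C@H](Cc2ccccc2)N1C(=O)CCC=C | intermediate
6 | Z-dibutylboron enolate of 5 (not isolated) | O=C1OC[C@H](Cc2ccccc2)N1/C(OB(CCCC)CCCC)=C/CC=C | intermediate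
7 | dibutylboron aldolate of 8 (not isolated) | O=C1OC[C@H](Cc2ccccc2)N1C(=O)[C@@H](CC=C)[C@H](OB(CCCC)CCCC)c1cc(OC)c(O[Si](C)(C)C(C)(C)C)c(OC)c1 | intermediate
8 | (4S)-4-benzyl-3-[(2S)-2-[(S)-ArSi(hydroxy)methyl]pent-4-enoyl]-1,3-oxazolidin-2-one | O=C1OC[C@H](Cc2ccccc2)N1C(=O)[C@@H](CC=C)[C@H](O)c1cc(OC)c(O[Si](C)(C)C(C)(C)C)c(OC)c1 | intermediate
9 | (1S,2R)-1-ArSi-2-(prop-2-en-1-yl)propane-1,3-diol | OC[C@@H](CC=C)[C@H](O)c1cc(OC)c(O[Si](C)(C)C(C)(C)C)c(OC)c1 | intermediate
10 | 4-formyl-2,6-dimethoxyphenyl acetate | COc1cc(C=O)cc(OC)c1OC(C)=O | intermediate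
11 | 4-(dimethoxymethyl)-2,6-dimethoxyphenyl acetate (not isolated) | COC(OC)c1cc(OC)c(OC(C)=O)c(OC)c1 | intermediate
12 | (2S,4S,5R)-2-ArAc-4-ArSi-5-(prop-2-en-1-yl)-1,3-dioxane | C=CC[C@@H]1CO[C@H](c2cc(OC)c(OC(C)=O)c(OC)c2)O[C@@H]1c1cc(OC)c(O[Si](C)(C)C(C)(C)C)c(OC)c1 | intermediate
13 | 3-[(2S,4S,5R)-2-ArAc-4-ArSi-1,3-dioxan-5-yl]propane-1,2-diol, both carbinol epimers (not isolated) | OCC(O)C[C@@H]1CO[C@H](c2cc(OC)c(OC(C)=O)c(OC)c2)O[C@@H]1c1cc(OC)c(O[Si](C)(C)C(C)(C)C)c(OC)c1 | intermediate
14 | 2-[(2S,4S,5R)-2-ArAc-4-ArSi-1,3-dioxan-5-yl]acetaldehyde | O=CC[C@@H]1CO[C@H](c2cc(OC)c(OC(C)=O)c(OC)c2)O[C@@H]1c1cc(OC)c(O[Si](C)(C)C(C)(C)C)c(OC)c1 | intermediate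
15 | trimethylsilyl enol ether of 14, E/Z mixture (not isolated) | C[Si](C)(C)OC=C[C@@H]1CO[C@H](c2cc(OC)c(OC(C)=O)c(OC)c2)O[C@@H]1c1cc(OC)c(O[Si](C)(C)C(C)(C)C)c(OC)c1 | intermediate
16 | (4R,5S)-2-ArAc-5-ArSi-4-[(trimethylsilyloxy)methyl]oxolane-3-carbaldehyde, epimers at C2 and C3 (not isolated) | O=CC1C(c2cc(OC)c(OC(C)=O)c(OC)c2)O[C@H](c2cc(OC)c(O[Si](C)(C)C(C)(C)C)c(OC)c2)[C@H]1CO[Si](C)(C)C | intermediate
17 | (2E,3R,4S)-2-(ArAc-methylidene)-4-ArSi-4-(trimethylsilyloxy)-3-[(trimethylsilyloxy)methyl]butanal (not isolated) | COc1cc(/C=C(/C=O)[C@H](CO[Si](C)(C)C)[C@H](O[Si](C)(C)C)c2cc(OC)c(O[Si](C)(C)C(C)(C)C)c(OC)c2)cc(OC)c1OC(C)=O | intermediate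
18 | (1S,2R)-7-acetoxy-1-ArSi-6,8-dimethoxy-2-[(trimethylsilyloxy)methyl]-1,2-dihydronaphthalene-3-carbaldehyde | COc1cc([C@H]2c3c(cc(OC)c(OC(C)=O)c3OC)C=C(C=O)[C@@H]2CO[Si](C)(C)C)cc(OC)c1O[Si](C)(C)C(C)(C)C | intermediate
19 | (1S,2R)-7-hydroxy-1-(4-hydroxy-3,5-dimethoxyphenyl)-2-(hydroxymethyl)-6,8-dimethoxy-1,2-dihydronaphthalene-3-carbaldehyde | COc1cc([C@H]2c3c(cc(OC)c(O)c3OC)C=C(C=O)[C@@H]2CO)cc(OC)c1O | target

**Step count and risks**

Total steps: 9. Longest linear sequence: 7 steps (steps 2, 3, 4, 6, 7, 8, 9).

Steps most likely to fail: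

1. Step 8. What may go wrong: fragmentation of the opened acetal (release of the ring A aldehyde and an untethered benzylic cation) or ionisation at the future C1 before the C4–C3 bond exists, followed by loss of the C2 proton and erosion of enantiomeric purity; stalling at the tetrahydrofuran stage; formation of a Z-enal that cannot close; closure through the pendant ring. Fallback (known chemistry, the two bonds made one after the other and intermolecularly), setting out from diol 9 and returning at target 19: selective silylation of the primary hydroxyl (TBDPSCl, imidazole) would give (1S,2R)-2-{[(tert-butyldiphenylsilyl)oxy]methyl}-1-ArSi-pent-4-en-1-ol F1. Lemieux–Johnson cleavage of its alkene would give the γ-hydroxy aldehyde as its lactol, (4R,5S)-5-ArSi-4-{[(tert-butyldiphenylsilyl)oxy]methyl}oxolan-2-ol F2. A pyrrolidine/benzoic acid-catalysed crossed aldol condensation of F2 with aldehyde 2 would give the (2E,3R,4S)-2-arylidene-4-hydroxy aldehyde F3. TFA in CH2Cl2 at low temperature would ionise its benzylic alcohol and close ring B (the established acid cyclisation of benzylic-hydroxylated lignan precursors) to the tris-silyl ether of the target F4. Bu4NF/AcOH in THF would then remove all three silyl groups and give 19.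

2. Step 6. What may go wrong: acid-induced ionisation of the electron-rich benzylic C–O bond of 9 (elimination or oligomerisation), acetyl transfer from the aryl acetate to the primary alcohol, or incomplete exchange. Fallback, setting out from diol 9 and returning at dioxane 12: silylation of both hydroxyls (TMSCl, Et3N) would give the bis(trimethylsilyl) ether of the diol F5, which would be condensed directly with aldehyde 10 under catalytic TMSOTf in CH2Cl2 at −78 °C. This is an aprotic, kinetically controlled silyl-transfer acetalisation in place of the protic equilibrium; a mixture at the acetal carbon would be harmless because that centre becomes sp2 in step 8.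

3. Step 9. What may go wrong: air oxidation of the phenoxide-bearing dihydronaphthalene under base (dehydrogenation towards the naphthalene), or sluggish cleavage of the doubly ortho-substituted aryl silyl ether. Fallback, setting out from 18 and returning at target 19, in two base-free stages: Bu4NF/AcOH in THF at 0 °C would remove both silyl groups and give the ring A mono-acetate of the target F6; NH4OAc in aqueous MeOH at rt (neutral solvolysis of aryl acetates) would then release the last phenol and give 19.

Further compounds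
F1 | step 8 | (1S,2R)-2-{[(tert-butyldiphenylsilyl)oxy]methyl}-1-ArSi-pent-4-en-1-ol | CC(C)(C)[Si](c1ccccc1)(c1ccccc1)OC[C@@H](CC=C)[C@H](O)c1cc(OC)c(O[Si](C)(C)C(C)(C)C)c(OC)c1
F2 | step 8 | (4R,5S)-5-ArSi-4-{[(tert-butyldiphenylsilyl)oxy]methyl}oxolan-2-ol (anomer mixture) | OC1C[C@H](CO[Si](c2ccccc2)(c2ccccc2)C(C)(C)C)[C@@H](c2cc(OC)c(O[Si](C)(C)C(C)(C)C)c(OC)c2)O1
F3 | step 8 | (2E,3R,4S)-2-(ArSi-methylidene)-3-{[(tert-butyldiphenylsilyl)oxy]methyl}-4-ArSi-4-hydroxybutanal | COc1cc(/C=C(/C=O)[C@H](CO[Si](c2ccccc2)(c2ccccc2)C(C)(C)C)[C@H](O)c2cc(OC)c(O[Si](C)(C)C(C)(C)C)c(OC)c2)cc(OC)c1O[Si](C)(C)C(C)(C)C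
F4 | step 8 | (1S,2R)-7-[(tert-butyldimethylsilyl)oxy]-1-ArSi-2-{[(tert-butyldiphenylsilyl)oxy]methyl}-6,8-dimethoxy-1,2-dihydronaphthalene-3-carbaldehyde | COc1cc([C@H]2c3c(cc(OC)c(O[Si](C)(C)C(C)(C)C)c3OC)C=C(C=O)[C@@H]2CO[Si](c2ccccc2)(c2ccccc2)C(C)(C)C)cc(OC)c1O[Si](C)(C)C(C)(C)C
F5 | step 6 | (1S,2R)-1-ArSi-2-(prop-2-en-1-yl)-1,3-bis(trimethylsilyloxy)propane | C[Si](C)(C)OC[C@@H](CC=C)[C@H](O[Si](C)(C)C)c1cc(OC)c(O[Si](C)(C)C(C)(C)C)c(OC)c1
F6 | step 9 | (1S,2R)-7-acetoxy-1-(4-hydroxy-3,5-dimethoxyphenyl)-2-(hydroxymethyl)-6,8-dimethoxy-1,2-dihydronaphthalene-3-carbaldehyde | COc1cc([C@H]2c3c(cc(OC)c(OC(C)=O)c3OC)C=C(C=O)[C@@H]2CO)cc(OC)c1O
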